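The route rests on disconnecting the C3–N and C4–O bonds of ring A back to a C3=C4 alkene. One osmium-catalysed aminohydroxylation adds a benzyl carbamate nitrogen to C3 and a hydroxyl to C4 in a single syn event, setting both stereocentres last. The step exploits the folded bicyclo[3.3.1]nonane: ring B (C6–C8) lies under the endo face of the ring A alkene, so the reagent reaches only the exo face, and C3 (next to the C2 methylene) is less encumbered than C4 (next to bridgehead C5). The precursor is 7,8-epoxy-1-hydroxy-6-methoxybicyclo[3.3.1]non-3-en-9-one, carrying every other stereocentre, made by gold-catalysed 6-endo-dig closure of ring A and Wharton/directed-epoxidation chemistry in ring B.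

Key step: step 12

Convention: locants are those of the target bicycle throughout (C1 carbinol bridgehead, C5 CH bridgehead, C9 ketone, ring A = C2–C4, ring B = C6–C8); exo means on the face of a ring turned away from the other ring.

Assumption: the sense of induction of the chiral lithium amide in step 4 is to be confirmed by a pilot run; the (R,R)-amide is written and its enantiomer is used if the opposite arm is deprotonated.

Step 1
Reactants: 1 cyclohexane-1,3-dione
Product: 2 2-diazocyclohexane-1,3-dione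
Conditions: 4-acetamidobenzenesulfonyl azide, Et3N, MeCN, 0 °C → rt
Reagents that add atoms: 4-acetamidobenzenesulfonyl azide, CC(=O)Nc1ccc(cc1)S(=O)(=O)N=[N+]=[N-]
Why: Regitz diazo transfer to the doubly activated C2 methylene of a 1,3-diketone is a standard reaction and creates no stereocentre.

Step 2
Reactants: 2 2-diazocyclohexane-1,3-dione; 3 4-methoxybenzyl alcohol
Product: 4 2-[(4-methoxybenzyl)oxy]cyclohexane-1,3-dione (rests as its enol)
Conditions: Rh2(OAc)4 (1 mol%), 3 (1.5 equiv), ClCH2CH2Cl, 80 °C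
Reagents that add atoms: none
Why: Rhodium-carbenoid O–H insertion of the diazo diketone into the primary alcohol installs the C2 ether oxygen in one operation with loss of N2.

Step 3
Reactants: 4 2-[(4-methoxybenzyl)oxy]cyclohexane-1,3-dione; 5 propargyl bromide
Product: 6 2-[(4-methoxybenzyl)oxy]-2-(prop-2-yn-1-yl)cyclohexane-1,3-dione (achiral, prochiral)
Conditions: KOH (1.05 equiv), 5 (1.5 equiv), H2O, rt → 50 °C
Reagents that add atoms: none
Why: C-alkylation of a 2-substituted cyclohexane-1,3-dione enolate with a propargylic halide in water, where hydrogen bonding to the enolate oxygens favours attack through carbon, builds the quaternary carbon.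

Step 4
Reactants: 6 2-[(4-methoxybenzyl)oxy]-2-(prop-2-yn-1-yl)cyclohexane-1,3-dione
Product: 8 (2R)-3-[(tert-butyldimethylsilyl)oxy]-2-[(4-methoxybenzyl)oxy]-2-(prop-2-yn-1-yl)cyclohex-3-en-1-one, via lithium enolate 7 (not isolated)
Conditions: (R,R)-bis(1-phenylethyl)amine (1.2 equiv), n-BuLi (1.15 equiv), LiCl, THF, −100 °C; then TBSOTf, −100 → −78 °C
Reagents that add atoms: tert-butyldimethylsilyl trifluoromethanesulfonate, CC(C)(C)[Si](C)(C)OS(=O)(=O)C(F)(F)F
Why: Enantioselective deprotonation of a prochiral ketone by a C2-symmetric chiral lithium amide (desymmetrising enolisation) should remove a proton from only one of the two enantiotopic CH2C=O arms, which turns the quaternary carbon into the (R) stereocentre, and O-silylation fixes that enolate.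

Step 5
Reactants: 8 (2R)-3-[(tert-butyldimethylsilyl)oxy]-2-[(4-methoxybenzyl)oxy]-2-(prop-2-yn-1-yl)cyclohex-3-en-1-one
Product: 9 (1S,5R)-1-[(4-methoxybenzyl)oxy]bicyclo[3.3.1]non-3-ene-8,9-dione
Conditions: [(tBuXPhos)Au(NCMe)]SbF6 (3 mol%; tBuXPhos = 2-di-tert-butylphosphino-2′,4′,6′-triisopropylbiphenyl), acetone, H2O (2 equiv), rt
Reagents that add atoms: none
Why: Gold-catalysed carbocyclisation of a silyl enol ether onto a terminal alkyne (Conia-ene type), with a bulky biarylphosphine steering the enol carbon to the alkyne terminus (6-endo-dig over 5-exo-dig), should forge C4–C5 and ring A, the new bridgehead C5 being fixed by the cis span of the tether, and protodeauration with loss of silanol releases the C9 ketone.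

Step 6
Reactants: 9 (1S,5R)-1-[(4-methoxybenzyl)oxy]bicyclo[3.3.1]non-3-ene-8,9-dione
Product: 11 (1S,5S)-1-[(4-methoxybenzyl)oxy]bicyclo[3.3.1]nona-3,6-diene-8,9-dione, via trimethylsilyl enol ether 10 (not isolated)
Conditions: TMSOTf, Et3N, CH2Cl2, 0 °C; then Pd(OAc)2 (1.1 equiv), MeCN, rt
Reagents that add atoms: none
Why: Only C8 can enolise (C9 lies between a quaternary carbon and a bridgehead whose enol would break Bredt's rule), so soft enolisation followed by Saegusa–Ito oxidation should give the C6=C7 enone regiospecifically.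

Step 7
Reactants: 11 (1S,5S)-1-[(4-methoxybenzyl)oxy]bicyclo[3.3.1]nona-3,6-diene-8,9-dione
Product: 12 (1R,5S,6S,7S)-6,7-epoxy-1-[(4-methoxybenzyl)oxy]bicyclo[3.3.1]non-3-ene-8,9-dione (epoxide exo)
Conditions: TBHP (5.5 M in decane, 2 equiv), DBU (1.2 equiv), CH2Cl2, 0 °C → rt
Reagents that add atoms: tert-butyl hydroperoxide, CC(C)(C)OO
Why: Weitz–Scheffer nucleophilic epoxidation under non-aqueous conditions (chosen to spare the non-enolisable 1,3-dione from retro-Claisen cleavage) should attack C6 from the convex face away from ring A and so set C6 and C7 as the exo epoxide.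

Step 8
Reactants: 12 (1R,5S,6S,7S)-6,7-epoxy-1-[(4-methoxybenzyl)oxy]bicyclo[3.3.1]non-3-ene-8,9-dione
Product: 14 (1S,5S,6R)-6-hydroxy-1-[(4-methoxybenzyl)oxy]bicyclo[3.3.1]nona-3,7-dien-9-one (6-OH exo), via C8 hydrazone 13 (not isolated)
Conditions: N2H4·H2O (1.2 equiv), AcOH (0.3 equiv), MeOH, 0 °C → rt
Reagents that add atoms: none
Why: Wharton transposition, in which the C8 hydrazone of the epoxy ketone fragments irreversibly with loss of N2, should move the oxygen to C6 with its exo configuration retained and place the alkene at C7=C8, the near-stoichiometric hydrazine being drained through this channel from any reversible condensation at C9.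

Step 9
Reactants: 14 (1S,5S,6R)-6-hydroxy-1-[(4-methoxybenzyl)oxy]bicyclo[3.3.1]nona-3,7-dien-9-one
Product: 15 (1S,5S,6S,7S,8S)-7,8-epoxy-6-hydroxy-1-[(4-methoxybenzyl)oxy]bicyclo[3.3.1]non-3-en-9-one (epoxide exo, cis to 6-OH)
Conditions: VO(acac)2 (5 mol%), TBHP (1.5 equiv, decane), CH2Cl2, 0 °C → rt
Reagents that add atoms: tert-butyl hydroperoxide, CC(C)(C)OO
Why: Vanadium-catalysed hydroxyl-directed epoxidation should deliver oxygen to C7=C8 syn to the pseudo-axial C6 hydroxyl, that is on the exo face of ring B, and leave the unactivated C3=C4 alkene untouched.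

Step 10
Reactants: 15 (1S,5S,6S,7S,8S)-7,8-epoxy-6-hydroxy-1-[(4-methoxybenzyl)oxy]bicyclo[3.3.1]non-3-en-9-one
Product: 16 (1S,5S,6S,7S,8S)-7,8-epoxy-6-methoxy-1-[(4-methoxybenzyl)oxy]bicyclo[3.3.1]non-3-en-9-one
Conditions: NaH (1.5 equiv), MeI (3 equiv), THF/DMF, 0 °C → rt
Reagents that add atoms: iodomethane, CI
Why: Williamson O-methylation of the secondary alkoxide is safe here because the ketone has no enolisable α-hydrogen and the cis epoxy alkoxide cannot undergo Payne rearrangement, so no stereocentre is touched.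

Step 11
Reactants: 16 (1S,5S,6S,7S,8S)-7,8-epoxy-6-methoxy-1-[(4-methoxybenzyl)oxy]bicyclo[3.3.1]non-3-en-9-one
Product: 17 (1S,5S,6S,7S,8S)-7,8-epoxy-1-hydroxy-6-methoxybicyclo[3.3.1]non-3-en-9-one
Conditions: DDQ (1.5 equiv), CH2Cl2/pH 7 buffer 10:1, 0 °C → rt
Reagents that add atoms: none
Why: Oxidative cleavage of the 4-methoxybenzyl ether by DDQ (benzylic hydride abstraction, then hydrolysis of the oxocarbenium ion) should free the tertiary C1 hydroxyl under neutral conditions that spare epoxide and alkene.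

Step 12
Reactants: 17 (1S,5S,6S,7S,8S)-7,8-epoxy-1-hydroxy-6-methoxybicyclo[3.3.1]non-3-en-9-one; 18 benzyl carbamate
Product: 20 benzyl N-[(1S,3S,4R,5S,6S,7S,8S)-7,8-epoxy-1,4-dihydroxy-6-methoxy-9-oxobicyclo[3.3.1]nonan-3-yl]carbamate, via sodium benzyl N-chlorocarbamate 19 (not isolated)
Conditions: 18 (3.1 equiv), NaOH (3.05 equiv), t-BuOCl (3.05 equiv), n-PrOH/H2O 1:1, 0 °C, 10 min; then (DHQD)2PHAL (6 mol%), 17, K2OsO2(OH)4 (5 mol%), 0 °C → rt
Reagents that add atoms: water, O
Why: The N-chlorocarbamate anion turns the osmate into a ligand-bound imidotrioxoosmium species (octavalent osmium) that adds suprafacially across C3=C4 to an osmium azaglycolate (hexavalent osmium), and reoxidation by further N-chlorocarbamate plus hydrolysis releases the cis carbamate alcohol and restarts the cycle. The closest known reaction is the Sharpless asymmetric aminohydroxylation of cis-disubstituted cycloalkenes with carbamate nitrogen sources. No ring is closed. C3 and C4 are both set by the face of attack: the endo face of the ring A alkene lies under ring B, whose C7 hydrogen points at C3, so the osmium reagent can arrive only on the convex exo face, and the suprafacial mechanism then places N and O cis. The step needs regiocontrol (N to C3) and chemoselectivity over plain dihydroxylation: C3 is flanked by the C2 methylene and C4 by the branched bridgehead C5, so the bulkier imido end should bond to C3, a preference reinforced by the phthalazine ligand, whose rate acceleration also suppresses the ligand-free diol pathway. The α-ketol, the epoxide and the non-enolisable ketone should tolerate the weakly basic medium because the hydroxide is consumed in forming 19 before 17 is added.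

Step 13
Reactants: 20 benzyl N-[(1S,3S,4R,5S,6S,7S,8S)-7,8-epoxy-1,4-dihydroxy-6-methoxy-9-oxobicyclo[3.3.1]nonan-3-yl]carbamate
Product: 22 (1S,3S,4R,5S,6S,7S,8S)-3-amino-7,8-epoxy-1,4-dihydroxy-6-methoxybicyclo[3.3.1]nonan-9-one, via carbamic acid 21 (not isolated)
Conditions: H2 (1 atm), 10% Pd/C, EtOAc/MeOH, rt; used crude
Reagents that add atoms: none
Why: Hydrogenolysis of the benzylic C–O bond of the carbamate and spontaneous decarboxylation should give the free amine, while the epoxide (neither benzylic nor allylic) and the ketone are not reduced under these conditions.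

Step 14
Reactants: 22 (1S,3S,4R,5S,6S,7S,8S)-3-amino-7,8-epoxy-1,4-dihydroxy-6-methoxybicyclo[3.3.1]nonan-9-one; 23 (E)-dodec-2-enoic acid
Product: 25 (2E)-N-[(1S,3S,4R,5S,6S,7S,8S)-7,8-epoxy-1,4-dihydroxy-6-methoxy-9-oxobicyclo[3.3.1]nonan-3-yl]dodec-2-enamide (target), via benzotriazolyl ester 24 (not isolated)
Conditions: 23 (1.1 equiv), EDC·HCl (1.2 equiv), HOBt (1.2 equiv), CH2Cl2/DMF, 0 °C → rt
Reagents that add atoms: none
Why: Carbodiimide amide coupling through the benzotriazolyl ester should acylate the primary amine much faster than the secondary and tertiary hydroxyls and leave the (E)-alkene and all stereocentres intact.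

Compound list
1 | cyclohexane-1,3-dione | O=C1CCCC(=O)C1 | starting material
2 | 2-diazocyclohexane-1,3-dione | [N-]=[N+]=C1C(=O)CCCC1=O | intermediate
3 | 4-methoxybenzyl alcohol | COc1ccc(CO)cc1 | starting material
4 | 2-[(4-methoxybenzyl)oxy]cyclohexane-1,3-dione | O=C1CCCC(=O)C1OCc1ccc(OC)cc1 | intermediate
5 | propargyl bromide | BrCC#C | starting material
6 | 2-[(4-methoxybenzyl)oxy]-2-(prop-2-yn-1-yl)cyclohexane-1,3-dione | C#CCC1(OCc2ccc(OC)cc2)C(=O)CCCC1=O | intermediate
7 | lithium (6R)-6-[(4-methoxybenzyl)oxy]-5-oxo-6-(prop-2-yn-1-yl)cyclohex-1-en-1-olate | [Li+].C#CC[C@]1(OCc2ccc(OC)cc2)C(=O)CCC=C1[O-] | intermediate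
8 | (2R)-3-[(tert-butyldimethylsilyl)oxy]-2-[(4-methoxybenzyl)oxy]-2-(prop-2-yn-1-yl)cyclohex-3-en-1-one | C#CC[C@]1(OCc2ccc(OC)cc2)C(=O)CCC=C1O[Si](C)(C)C(C)(C)C | intermediate
9 | (1S,5R)-1-[(4-methoxybenzyl)oxy]bicyclo[3.3.1]non-3-ene-8,9-dione | C1=C[C@@H]2C(=O)[C@](OCc3ccc(OC)cc3)(C1)C(=O)CC2 | intermediate
10 | (1S,5R)-1-[(4-methoxybenzyl)oxy]-8-[(trimethylsilyl)oxy]bicyclo[3.3.1]nona-3,7-dien-9-one | C1=C[C@@H]2C(=O)[C@](OCc3ccc(OC)cc3)(C1)C(O[Si](C)(C)C)=CC2 | intermediate
11 | (1S,5S)-1-[(4-methoxybenzyl)oxy]bicyclo[3.3.1]nona-3,6-diene-8,9-dione | C1=C[C@@H]2C(=O)[C@](OCc3ccc(OC)cc3)(C1)C(=O)C=C2 | intermediate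
12 | (1R,5S,6S,7S)-6,7-epoxy-1-[(4-methoxybenzyl)oxy]bicyclo[3.3.1]non-3-ene-8,9-dione, epoxide exo | C1=C[C@@H]2C(=O)[C@](OCc3ccc(OC)cc3)(C1)C(=O)[C@H]1O[C@H]12 | intermediate
13 | C8 hydrazone of 12 | C1=C[C@@H]2C(=O)[C@](OCc3ccc(OC)cc3)(C1)C(=NN)[C@H]1O[C@H]12 | intermediate
14 | (1S,5S,6R)-6-hydroxy-1-[(4-methoxybenzyl)oxy]bicyclo[3.3.1]nona-3,7-dien-9-one, 6-OH exo | C1=C[C@@H]2C(=O)[C@](OCc3ccc(OC)cc3)(C1)C=C[C@H]2O | intermediate
15 | (1S,5S,6S,7S,8S)-7,8-epoxy-6-hydroxy-1-[(4-methoxybenzyl)oxy]bicyclo[3.3.1]non-3-en-9-one | C1=C[C@@H]2C(=O)[C@](OCc3ccc(OC)cc3)(C1)[C@H]1O[C@H]1[C@H]2O | intermediate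
16 | (1S,5S,6S,7S,8S)-7,8-epoxy-6-methoxy-1-[(4-methoxybenzyl)oxy]bicyclo[3.3.1]non-3-en-9-one | C1=C[C@@H]2C(=O)[C@](OCc3ccc(OC)cc3)(C1)[C@H]1O[C@H]1[C@H]2OC | intermediate
17 | (1S,5S,6S,7S,8S)-7,8-epoxy-1-hydroxy-6-methoxybicyclo[3.3.1]non-3-en-9-one | C1=C[C@@H]2C(=O)[C@](O)(C1)[C@H]1O[C@H]1[C@H]2OC | intermediate
18 | benzyl carbamate | NC(=O)OCc1ccccc1 | starting material
19 | sodium benzyl N-chlorocarbamate | [Na+].Cl[N-]C(=O)OCc1ccccc1 | intermediate
20 | benzyl N-[(1S,3S,4R,5S,6S,7S,8S)-7,8-epoxy-1,4-dihydroxy-6-methoxy-9-oxobicyclo[3.3.1]nonan-3-yl]carbamate | O=C(OCc1ccccc1)N[C@H]1C[C@@]2(O)C(=O)[C@@H]([C@H]1O)[C@H](OC)[C@@H]1O[C@@H]12 | intermediate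
21 | N-carboxy derivative (carbamic acid) of 22 | OC(=O)N[C@H]1C[C@@]2(O)C(=O)[C@@H]([C@H]1O)[C@H](OC)[C@@H]1O[C@@H]12 | intermediate
22 | (1S,3S,4R,5S,6S,7S,8S)-3-amino-7,8-epoxy-1,4-dihydroxy-6-methoxybicyclo[3.3.1]nonan-9-one | N[C@H]1C[C@@]2(O)C(=O)[C@@H]([C@H]1O)[C@H](OC)[C@@H]1O[C@@H]12 | intermediate
23 | (E)-dodec-2-enoic acid | CCCCCCCCC/C=C/C(=O)O | starting material
24 | 1H-benzotriazol-1-yl (E)-dodec-2-enoate | CCCCCCCCC/C=C/C(=O)On1nnc2ccccc12 | intermediate
25 | (2E)-N-[(1S,3S,4R,5S,6S,7S,8S)-7,8-epoxy-1,4-dihydroxy-6-methoxy-9-oxobicyclo[3.3.1]nonan-3-yl]dodec-2-enamide | CCCCCCCCC/C=C/C(=O)N[C@H]1C[C@@]2(O)C(=O)[C@@H]([C@H]1O)[C@H](OC)[C@@H]1O[C@@H]12 | target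

Total step count: 14. Longest linear sequence: 14 steps (1 → 25).

Steps most likely to fail

Step 12. What may go wrong: nitrogen is delivered to C4 instead of C3, or hydrolysis of the imido-osmium species outruns nitrogen transfer so that dihydroxylation takes over. The fallback sets out from 17. Rh2(esp)2-catalysed nitrene transfer from O-(2,4-dinitrophenyl)hydroxylamine in CF3CH2OH should give, again from the exo face, the 3,4-epimino compound (exo NH-aziridine) F1. Acylation of the aziridine nitrogen with acid 23 (EDC, DMAP, CH2Cl2) gives the N-acyl aziridine F2. NaI in acetone then triggers a Heine rearrangement: iodide can open only the C4–N bond from the rear (the rear of C3 is buried under C7 of ring B), and the amide oxygen displaces iodide with a second inversion, so the cis-fused oxazoline F3 carries N on C3 and O on C4, both exo. Brief hydrolysis with dilute aqueous acid in THF opens the oxazoline to the C4 ester of the C3 amine F4, and neutralisation with NaHCO3 lets the acyl group migrate from O to N. The fallback comes back to the route at the target 25.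

Step 4. What may go wrong: insufficient discrimination between the two enantiotopic CH2C=O arms, or proton exchange between enolate and ketone before silylation, either of which erodes the enantiomeric purity. The fallback sets out from 6. Desymmetrising mono-reduction with a ketoreductase (NADPH recycled by glucose and glucose dehydrogenase; baker's yeast as the classical alternative) should give the (2S,3S)-hydroxy ketone F5, drawn with the hydroxyl trans to the propargyl group; only its quaternary centre matters later. TBSOTf/Et3N silylates the alcohol and converts the remaining ketone into its only possible enol ether, giving the bis-silyl compound F6. The gold cyclisation of step 5 then gives the 8-exo-silyloxy bicyclic ketone F7, HF·pyridine frees the C8 alcohol F8, and Dess–Martin periodinane oxidises it to the dione. The fallback comes back to the route at 9.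

Step 8. What may go wrong: hydrazine condenses with the strained C9 ketone (hydrazone or bridging pyrazoline formation), or the 1,3-dione is cleaved by retro-Claisen attack before the Wharton fragmentation occurs. The fallback sets out from 11 and replaces steps 7 to 11. PMe3-catalysed oxa-Michael addition of MeOH to the enone from the exo face should give the 6-exo-methoxy dione F9. KHMDS/PhNTf2 at −78 °C converts the only enolisable ketone into the C7=C8 enol triflate F10, and Pd(OAc)2/PPh3/Bu3N/HCO2H reduces it to the methoxy diene F11. DDQ removes the 4-methoxybenzyl group to give the tertiary allylic alcohol F12, whose C1 hydroxyl directs VO(acac)2/TBHP epoxidation to the exo face of C7=C8. The fallback comes back to the route at 17.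

Further compounds
F1 | step 12 | 3,4-epimino-7,8-epoxy-1-hydroxy-6-methoxybicyclo[3.3.1]nonan-9-one, NH-aziridine on the exo face of ring A | N1[C@H]2C[C@@]3(O)C(=O)[C@@H]([C@H]21)[C@H](OC)[C@@H]1O[C@@H]13
F2 | step 12 | N-[(E)-dodec-2-enoyl] derivative of F1 | CCCCCCCCC/C=C/C(=O)N1[C@H]2C[C@@]3(O)C(=O)[C@@H]([C@H]21)[C@H](OC)[C@@H]1O[C@@H]13
F3 | step 12 | cis-fused 2-[(E)-undec-1-enyl]oxazoline spanning C3 (N) and C4 (O), both exo | CCCCCCCCC/C=C/C1=N[C@H]2C[C@@]3(O)C(=O)[C@@H]([C@H]2O1)[C@H](OC)[C@@H]1O[C@@H]13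
F4 | step 12 | C4 O-[(E)-dodec-2-enoyl] ester of amine 22 | N[C@H]1C[C@@]2(O)C(=O)[C@@H]([C@H]1OC(=O)/C=C/CCCCCCCCC)[C@H](OC)[C@@H]1O[C@@H]12
F5 | step 4 | (2S,3S)-3-hydroxy-2-[(4-methoxybenzyl)oxy]-2-(prop-2-yn-1-yl)cyclohexan-1-one | C#CC[C@]1(OCc2ccc(OC)cc2)[C@@H](O)CCCC1=O
F6 | step 4 | bis(tert-butyldimethylsilyl) derivative of F5 (silyl ether at the carbinol, silyl enol ether of the ketone) | C#CC[C@]1(OCc2ccc(OC)cc2)[C@@H](O[Si](C)(C)C(C)(C)C)CCC=C1O[Si](C)(C)C(C)(C)C
F7 | step 4 | 8-exo-[(tert-butyldimethylsilyl)oxy]-1-[(4-methoxybenzyl)oxy]bicyclo[3.3.1]non-3-en-9-one | C1=C[C@@H]2C(=O)[C@](OCc3ccc(OC)cc3)(C1)[C@@H](O[Si](C)(C)C(C)(C)C)CC2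
F8 | step 4 | 8-exo-hydroxy-1-[(4-methoxybenzyl)oxy]bicyclo[3.3.1]non-3-en-9-one | C1=C[C@@H]2C(=O)[C@](OCc3ccc(OC)cc3)(C1)[C@@H](O)CC2
F9 | step 8 | 6-exo-methoxy-1-[(4-methoxybenzyl)oxy]bicyclo[3.3.1]non-3-ene-8,9-dione | C1=C[C@@H]2C(=O)[C@](OCc3ccc(OC)cc3)(C1)C(=O)C[C@H]2OC
F10 | step 8 | 6-exo-methoxy-1-[(4-methoxybenzyl)oxy]-9-oxobicyclo[3.3.1]nona-3,7-dien-8-yl trifluoromethanesulfonate | C1=C[C@@H]2C(=O)[C@](OCc3ccc(OC)cc3)(C1)C(OS(=O)(=O)C(F)(F)F)=C[C@H]2OC
F11 | step 8 | 6-exo-methoxy-1-[(4-methoxybenzyl)oxy]bicyclo[3.3.1]nona-3,7-dien-9-one | C1=C[C@@H]2C(=O)[C@](OCc3ccc(OC)cc3)(C1)C=C[C@H]2OC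
F12 | step 8 | 1-hydroxy-6-exo-methoxybicyclo[3.3.1]nona-3,7-dien-9-one | C1=C[C@@H]2C(=O)[C@](O)(C1)C=C[C@H]2OC
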